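| setting | Sunday's | Monday's | flask |
|---|---|---|---|
| substrate | 5 mM | 20 mM | 10 mM |
| gas phase | 0.40 mM (held) | 0.40 mM (held) | 0.40 mM (held) |
| remark | run made earlier | run made earlier |  |
| time |  |  | 5.0 min |

| run | time / min | target / % |
|---|---|---|
| Sunday's | 0.333 | 6.7 |
| Sunday's | 1.00 | 18.6 |
| Sunday's | 2.00 | 26.0 |
| Sunday's | 3.00 | 29.1 |
| Sunday's | 4.00 | 26.7 |
| Monday's | 0.333 | 3.1 |
| Monday's | 1.00 | 5.1 |
| Monday's | 2.00 | 10.8 |
| Monday's | 3.00 | 15.2 |
| Monday's | 4.00 | 15.8 |

(scatter of a reading: 1 percentage point)
* how much target there is at 5.0 min, in percent of the substrate charged
* the change that raises the amount of target at 5.0 min, in percent of the substrate charged most ("none" if none brings more than 2 percentage points) (ochre / violet / none)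
* amount of target at 5.0 min, in percent of the substrate charged, after violet
- ochre: doubling the saturation concentration of gas phase, all else as stated
- violet: doubling the transfer coefficient of the gas phase, all else as stated
- at the start none of the gas phase is in solution

1. Each fraction of the charge not read as target is still substrate or has gone elsewhere, so the fractions add to one. Sunday's last two readings average 27.9 % and Monday's 15.5 %; my reckoning takes both as plateaus.

2. Sunday's 2.58 and Monday's 5.45 are loss ratios, the fraction not read as target divided by the fraction read as target. Taken on a plateau, this selectivity factor divides one accumulated amount by another, so time drops out; earlier in a run it still counts unreacted substrate.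

3. By 1.00 min, Sunday's run holds 0.930 mM target and Monday's 1.02 mM, from charges of 5 mM and 20 mM. Target formation barely follows the charge, so I take the loss ratio as a straight line in the charge.

4. The flask lies a third of the way along that line, giving 3.54 and 22.0 % target. It ends below Sunday's run because it has half Sunday's gas supply per charge.

5. Violet restores Sunday's gas per charge, so I expect about 27.9 %. Ochre also raises the dissolved ceiling to 0.800 mM, while violet leaves it at 0.40 mM, so I put ochre above violet, without a figure of its own, and choose ochre.

The forecast differs: 28 %, best none, and 25.5 % after violet, since “Doubling either saturation or transfer coefficient roughly doubles the gas supplied, overshooting the peak”.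

The flask gives 22.0 %; the best change is ochre, with a gain of 10 percentage points against 7.1 points for violet, which reaches 29.2 %.

    target ⇌ isomer of the product (K = 0.420, k = 0.0310 s⁻¹)
    gas phase ⇌ dissolved gas, rate k2*(csat - [dissolved gas]) (kL = 0.0740 s⁻¹)
    dissolved gas → decomposed reagent (k = 0.00170 s⁻¹)
    substrate → side product (k = 0.0120 s⁻¹)
    substrate + dissolved gas → target (k = 63.0 L mol⁻¹ s⁻¹)

At 5.00 min, the flask holds 0.0315 % substrate, 68.7 % side product and 9.25 % isomer of the product, and its target still reads 22.0 % at 50.0 min. The neighbouring flask charged with 2.5 mM of substrate takes the same line, which gives a loss ratio of 2.11 and 32.2 % target. That neighbouring flask gives 33.7 % target.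

(The runs were generated by integration for an exercise; scatter was added.)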